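## The problem

The target is a C30 triterpenoid built from two bicyclic halves: a trans-fused perhydro-1-benzoxepine (ring A oxepane, ring B cyclohexane) and a cis-fused hydroazulene (ring C cycloheptene, ring D cyclopentane). They are joined by a CH2CH2 bridge from the ring B methine C6 to the tetrasubstituted alkene carbon C5 of ring C. Benzoxepine numbering is used for rings A/B (O1, C2 = CMe2, C3 = CHOH, C5a = quaternary C–Me, C6, C7 = C(Me)OH, C9a = CH–O) and azulene numbering for rings C/D (C1 = C(Me)OH, C3a and C8a = fusion CH, C4 = CMe2, C5=C6 alkene, C7 = CHOH).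

There are nine stereocentres in two sets, five in rings A/B and four in rings C/D. The bridge insulates the sets from each other, so each half has to be made as one enantiomer and the halves joined late.

In rings C/D only the secondary carbinol C7 is easy to buy. It has to set C3a, and C3a then has to set C8a and, through the cup shape of the cis-fused bicycle, the tertiary carbinol C1. In rings A/B, C3 and C9a have the configurations of two epoxide carbons of opposite sense, C5a follows from anti opening, C6 is epimerisable next to a carbonyl, and the axial hydroxyl at C7 calls for equatorial delivery of methyl to a ketone.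

The two tertiary alcohols dehydrate under acid, and the allylic C7 carbinol on a tetrasubstituted alkene ionises easily. The alkene itself rules out late ozonolysis or epoxidation, and β-oxygenated ketones on the way can lose their oxygen by elimination. The most hindered bond is the one from C5, flanked by CMe2 and the methylated C6, to the bridge.

The feature that opens the structure is in ring C. C4 (CMe2) and the adjacent fusion carbon C3a are the two carbons of a prenyl-type alkene, C3, C2 and C1 complete a 5-methylhex-4-enoyl chain, and the other five ring C carbons (C5, C6, C7, C8, C8a) are a 4-oxygenated cyclopentanone. Ring C is therefore a cyclopentanone enlarged by exactly the two alkene carbons, which is the signature of a de Mayo reaction.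

## Retrosynthesis

**End game.** Target 31 comes from its bis-silyl ether 30, and 30 from the spiro-epoxide 29 by hydride opening at the CH2 terminus. The C1 carbinol is carried as an epoxide because an epoxide has no acidic proton and survives enolate chemistry and cross-coupling. Its oxygen must sit on the face of the fusion hydrogens, which epoxidation of a methylene group from the convex face provides. Direct methyl addition to a C1 ketone would give the epimer.

**Union.** 29 is cut between C5 of ring C and the bridge CH2, giving enol triflate 13 and vinyl carbinol 27 (B-alkyl Suzuki coupling via borane 28). A cut at the ring B end would require alkylation of a secondary carbon next to a quaternary centre. A cut in the middle of the bridge would need two extra functional handles. The chosen cut needs only a ketone with one enolisable side on one half and a vinyl group on the other. It asks the coupling to tolerate a tetrasubstituted triflate beside a quaternary carbon.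

**Ring C/D adjustments.** 13 comes from methyl ketone 12, which comes from ketone 11 by alkylation at C6, the only enolisable position. 11 comes from methylene ketone 10 by epoxidation, and 10 from diketone 9 by methylenation of the less hindered ring D carbonyl. No skeletal bond is made in this stretch.

**Key disconnection.** 9 is cut at C3a–C8a and C4–C5 and rejoined at C5–C8a, leading back to the ring enol acetate 7 through the cyclobutane photoadduct 8. An aldol or Michael cut of the 1,5-diketone is blocked because C4 is quaternary. A two-component cycloaddition would leave regiochemistry open. Here the three-atom acyl tether dictates which carbons join. The bicycle with three stereocentres becomes a monocyclic cyclopentene with one purchasable stereocentre. The forward reaction must give the straight adduct, add anti to the silyloxy group and fragment without losing that group.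

**Photosubstrate.** 7 comes from diketone 6 by O-acetylation on the ring oxygen. 6 comes from C-acylation of the regiodefined lithium enolate 5 with imidazolide 4 (from acid 3). Enolate 5 comes from silyl enol ether 2, made by conjugate hydrosilylation of enone 1. Only this enolate is usable, since its regioisomer would expel the β-silyloxy group.

**Ring A/B adjustments.** 27 comes from vinyl ketone 26 by methyl addition anti to the axial C5a methyl, which gives the required axial hydroxyl at C7. Hydration of an alkene or biogenetic anti addition would give the equatorial one. 26 derives from β-keto ester 22 through diol 23, hydroxy aldehyde 24 and vinyl alcohol 25, so the ester carbon becomes the first bridge carbon.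

**Rings A and B together.** 22 is cut at C5a–C6 and O1–C2, leading to the acyclic diepoxy silyl enol ether 21 (epoxonium cascade). Stepwise closure of the oxepane from a hydroxy epoxide has a 6-exo versus 7-endo problem, which the cascade avoids because the ether oxygen is the internal epoxide oxygen. 21 comes from β-keto ester 20, and 20 from diepoxy alcohol 16 and methyl acetoacetate 17, through triflate 18 and dianion 19. Because C3 and C9a need epoxides of opposite sense, 16 is made in two controlled steps from geraniol 14 through epoxy alcohol 15: Sharpless epoxidation for the allylic alkene, then ketone-catalysed epoxidation with the enantiomeric catalyst for the remote one.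

## Roads not taken

**Alternative 1:** Cut the C1–C8a bond of ring D. In the forward sense SmI2 would reduce the side-chain methyl ketone of the cross-conjugated cycloheptadienone A2 to a ketyl, which adds 5-exo to the β-carbon of the disubstituted enone and gives hydroxy enone A1.
- Merits: the tertiary carbinol and the second fusion centre form in one step, with the hydroxyl expected anti to the enone-bearing chain, as the target needs. A1 already has the C6 methyl and the ring alkene. This road spares the three steps (6, 7 and 21) that the chosen plan spends on the C1 carbinol, and in that respect it is better.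
- Weak points: A1 carries a methyl group where the bridge must go, so the union would need γ-functionalisation of an extended enolate at a carbon next to CMe2, with α/γ ambiguity. The dienone of A2 is more easily reduced by divalent samarium than the methyl ketone. The single stereocentre of A2, next to a quaternary carbon, needs its own asymmetric synthesis, and the C7 ketone of A1 still has to be reduced to one carbinol epimer.
- Comparison: the chosen plan sets against the shorter carbinol construction a chiral-pool origin for all four ring C/D stereocentres and a bridge attachment through a ketone that can form only one enol triflate.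

**Alternative 2:** Cut the C5a–C9a bond of ring A. The silyl ketene acetal of the seven-membered glycolate lactone A4 (LiN(SiMe3)2, Me3SiCl) would rearrange on warming (Ireland–Claisen) to the oxepene acid A3. The quaternary carbon is joined to the ether CH while the lactone C–O bond breaks.
- Merits: both ring A C–O bonds are made earlier by ordinary etherification, so no regiochemical question of epoxide opening arises. The quaternary centre and the ether methine are set by a sigmatropic shift. In this respect the road is better than the cascade of step 14.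
- Weak points: a boat transition state and a geometrically pure trisubstituted alkene in A4 are required. A4 itself needs a tertiary ether. Ring B, with the C6 and C7 centres, must still be annulated from the allyl and carboxyl groups of A3, and the ring alkene reduced. The hydroazulene is not addressed at all.
- Comparison: the chosen plan closes rings A and B in one operation from an acyclic diepoxide and reaches 27 in ten steps, at the price of one step of real risk.

**Alternative 3:** Cut C3a–C4 and C6–C7 of ring C. The 1,1,3-trimethyl oxyallyl cation from dibromo ketone A6 and Fe2(CO)9 would add across the termini of the ring D siloxydiene A7 to give cycloheptenone A5.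
- Merits: it is convergent, and A5 already carries the C6 methyl, the C5 ketone ready for triflation, the protected C7 carbinol and the C1 carbinol. On paper it is about five steps shorter than the chosen sequence to 13, which is a real advantage in step economy.
- Weak points: two unsymmetrical partners can join in two orientations. The nucleophilic diene terminus is the ring carbon, and whether it bonds to the CMe2 or the CHMe end of the cation is not secured. Facial selectivity depends on a quaternary carbon bearing methyl and silyloxy groups of similar size. The remaining C8–C8a alkene must be hydrogenated to the cis fusion, and A7 needs an enantioselective tertiary carbinol synthesis.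
- Comparison: the chosen plan is longer, but its regiochemistry is enforced by a tether and every stereocentre is relayed from a purchased one.

Key step: step 5

Assumptions: compound 6 is drawn as its diketone tautomer (C2 is enolisable and undefined). D-(−)-diethyl tartrate and the L-fructose-derived epoxidation ketone are taken as purchasable reagents.

## Route

Step 1
Reactants: 1 (R)-4-(tert-butyldimethylsilyloxy)cyclopent-2-en-1-one
Product: 2 (S)-tert-butyl{[3-(dimethylphenylsilyloxy)cyclopent-3-en-1-yl]oxy}dimethylsilane
Conditions: [(Ph3P)CuH]6 (3 mol %), PhMe2SiH, toluene, 0 °C to rt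
Reagents that add atoms: dimethylphenylsilane, C[SiH](C)c1ccccc1
Why: Copper hydride-catalysed 1,4-hydrosilylation delivers hydride to the β-carbon and gives only the enol ether on the side remote from the silyloxy carbon; the existing stereocentre is untouched.

Step 2
Reactants: 3 5-methylhex-4-enoic acid
Product: 4 1-(5-methylhex-4-enoyl)imidazole
Conditions: 1,1'-carbonyldiimidazole, THF, rt
Reagents that add atoms: 1,1'-carbonyldiimidazole, O=C(n1ccnc1)n1ccnc1
Why: Standard acid activation as the acyl imidazolide, an acyl donor without a Lewis acid that could cyclise the acyl group onto its own alkene.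

Step 3
Reactants: 2 (S)-tert-butyl{[3-(dimethylphenylsilyloxy)cyclopent-3-en-1-yl]oxy}dimethylsilane; 4 1-(5-methylhex-4-enoyl)imidazole
Product: 6 (4S)-4-(tert-butyldimethylsilyloxy)-2-(5-methylhex-4-enoyl)cyclopentan-1-one, via lithium enolate 5 (not isolated)
Conditions: MeLi, THF, 0 °C; LiN(SiMe3)2, −78 °C; then 4, −78 to −30 °C; aq. NH4Cl
Reagents that add atoms: none
Why: Cleavage of the silyl enol ether with MeLi gives the regiodefined lithium enolate, which is C-acylated by the imidazolide (Claisen-type acylation); the extra amide base takes up the acidic proton of the 1,3-diketone so that the enolate is not equilibrated to the isomer that would expel silyloxide.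

Step 4
Reactants: 6 (4S)-4-(tert-butyldimethylsilyloxy)-2-(5-methylhex-4-enoyl)cyclopentan-1-one
Product: 7 (4S)-4-(tert-butyldimethylsilyloxy)-2-(5-methylhex-4-enoyl)cyclopent-1-en-1-yl acetate
Conditions: AcCl, pyridine, CH2Cl2, 0 °C
Reagents that add atoms: acetyl chloride, CC(=O)Cl
Why: O-acylation of the enolised 2-acylcyclopentanone on the less hindered ring oxygen, as known for enol esters of 2-acylcyclopentanones, leaves the side-chain carbonyl as the enone carbonyl; the mild base does not touch the β-silyloxy group.

Step 5
Reactants: 7 (4S)-4-(tert-butyldimethylsilyloxy)-2-(5-methylhex-4-enoyl)cyclopent-1-en-1-yl acetate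
Product: 9 (3aR,7S,8aR)-7-(tert-butyldimethylsilyloxy)-4,4-dimethyloctahydroazulene-1,5-dione, via photoadduct 8 (not isolated)
Conditions: hν (medium-pressure Hg lamp, Pyrex, λ > 290 nm), degassed cyclohexane (0.01 M), rt; concentrate; K2CO3 (0.3 equiv), MeOH, 0 °C
Reagents that add atoms: none
Why: Intramolecular de Mayo reaction (enone–alkene [2+2] photocycloaddition, then retro-aldol). The excited β-acetoxy enone bonds from its α-carbon to the alkene CH in a 1,5-closure (five-membered ring D, rule of five), and the 1,4-biradical then closes the cyclobutane between the acetoxy carbon and CMe2; the three-atom acyl tether allows only this straight adduct 8. The tethered alkene adds to the cyclopentene face anti to the silyloxy group, which fixes C3a relative to C7. Methanolysis of the acetate frees a cyclobutanolate, and retro-aldol cleavage of the bond shared by the four-membered and the original five-membered ring inserts the two alkene carbons and opens the seven-membered ring C as a 1,5-diketone. The ring D enolate formed is protonated at C8a on the face away from the neighbouring CMe2, that is cis to H-3a, and the cis-fused cyclopentanone is also expected to be the stable epimer under the carbonate conditions. The closest known reaction type is the de Mayo reaction of enol acetates of 2-(alk-4-enoyl)cyclopentanones to bicyclo[5.3.0]decanediones. The step needs straight over crossed addition (tether), anti facial selectivity (silyloxy group) and survival of the β-silyloxy ketone (catalytic carbonate at 0 °C).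

Step 6
Reactants: 9 (3aR,7S,8aR)-7-(tert-butyldimethylsilyloxy)-4,4-dimethyloctahydroazulene-1,5-dione
Product: 10 (3aR,7S,8aR)-7-(tert-butyldimethylsilyloxy)-4,4-dimethyl-1-methylideneoctahydroazulen-5-one
Conditions: Zn, CH2Br2, TiCl4, THF/CH2Cl2, 0 °C to rt
Reagents that add atoms: dibromomethane, BrCBr
Why: Takai–Lombardo methylenation is non-basic, so neither C8a nor the β-silyloxy ketone is disturbed, and it selects the ring D carbonyl over the ring C carbonyl, which is shielded by the adjacent quaternary carbon.

Step 7
Reactants: 10 (3aR,7S,8aR)-7-(tert-butyldimethylsilyloxy)-4,4-dimethyl-1-methylideneoctahydroazulen-5-one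
Product: 11 (1R,3aR,7S,8aR)-7-(tert-butyldimethylsilyloxy)-4,4-dimethyloctahydrospiro[azulene-1,2'-oxiran]-5-one
Conditions: mCPBA, NaHCO3, CH2Cl2, 0 °C
Reagents that add atoms: 3-chloroperoxybenzoic acid, O=C(OO)c1cccc(Cl)c1
Why: Prilezhaev epoxidation of the 1,1-disubstituted alkene is much faster than Baeyer–Villiger oxidation of the hindered ketone; the peracid approaches the convex face of the cis-fused bicycle, syn to the fusion hydrogens, which places the oxygen where the C1 hydroxyl must be.

Step 8
Reactants: 11 (1R,3aR,7S,8aR)-7-(tert-butyldimethylsilyloxy)-4,4-dimethyloctahydrospiro[azulene-1,2'-oxiran]-5-one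
Product: 12 (1R,3aR,7S,8aR)-7-(tert-butyldimethylsilyloxy)-4,4,6-trimethyloctahydrospiro[azulene-1,2'-oxiran]-5-one (C6 epimers)
Conditions: LiN(iPr)2, THF, −78 °C; MeI, DMPU, −78 to −40 °C
Reagents that add atoms: iodomethane, CI
Why: Enolate alkylation; C6 is the only enolisable position because C4 is quaternary, and the lithium enolate of a β-silyloxy ketone is stable to elimination at low temperature. The new centre becomes sp2 in the next step.

Step 9
Reactants: 12 (1R,3aR,7S,8aR)-7-(tert-butyldimethylsilyloxy)-4,4,6-trimethyloctahydrospiro[azulene-1,2'-oxiran]-5-one (C6 epimers)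
Product: 13 (1R,3aR,7S,8aR)-7-(tert-butyldimethylsilyloxy)-4,4,6-trimethyl-3,3a,4,7,8,8a-hexahydro-2H-spiro[azulene-1,2'-oxiran]-5-yl trifluoromethanesulfonate
Conditions: KN(SiMe3)2, THF, −78 °C; PhNTf2, −78 to −20 °C; aq. NH4Cl
Reagents that add atoms: N-phenylbis(trifluoromethanesulfonimide), O=S(=O)(N(c1ccccc1)S(=O)(=O)C(F)(F)F)C(F)(F)F
Why: Enolate O-triflation; the single α-hydrogen left gives the tetrasubstituted enol triflate as the only regioisomer, fixing the position of the ring C alkene.

Step 10
Reactants: 14 geraniol
Product: 15 (2R,3R)-2,3-epoxygeraniol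
Conditions: Ti(OiPr)4 (5 mol %), D-(−)-diethyl tartrate (7 mol %), t-BuOOH, 4 Å sieves, CH2Cl2, −20 °C
Reagents that add atoms: tert-butyl hydroperoxide, CC(C)(C)OO
Why: Sharpless asymmetric epoxidation touches only the allylic alkene; the D-tartrate sets the (2R,3R) epoxide, which will become C9a and, after inversion, C5a.

Step 11
Reactants: 15 (2R,3R)-2,3-epoxygeraniol
Product: 16 (2R,3R,6S)-2,3:6,7-diepoxygeraniol
Conditions: L-fructose-derived Shi ketone (enantiomer of the usual catalyst, 30 mol %), KHSO5 (as 2KHSO5·KHSO4·K2SO4), K2CO3, Bu4NHSO4, MeCN/(MeO)2CH2/aq. buffer pH 10.5, 0 °C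
Reagents that add atoms: potassium peroxymonosulfate, [K+].[O-]S(=O)(=O)OO
Why: Shi epoxidation of the one remaining trisubstituted alkene; the chiral dioxirane and not the remote epoxide controls the face, and the enantiomeric catalyst gives the (6S) epoxide, the future C3, of opposite sense to the first epoxide.

Step 12
Reactants: 16 (2R,3R,6S)-2,3:6,7-diepoxygeraniol; 17 methyl acetoacetate
Product: 20 methyl (6R,7R,10S)-6,7:10,11-diepoxy-7,11-dimethyl-3-oxododecanoate, via epoxy triflate 18 (not isolated), via acetoacetate dianion 19 (not isolated)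
Conditions: 16: Tf2O, 2,6-lutidine, CH2Cl2, −78 °C; 17: NaH, THF, 0 °C, then n-BuLi; combine at −78 to −40 °C; aq. NH4Cl
Reagents that add atoms: none
Why: γ-Alkylation of the acetoacetate dianion by the primary triflate (SN2 at the CH2 beside the epoxide, far faster than epoxide opening at −78 °C) attaches the β-keto ester terminator with both epoxides already in place, so the keto ester never meets the epoxidation oxidant.

Step 13
Reactants: 20 methyl (6R,7R,10S)-6,7:10,11-diepoxy-7,11-dimethyl-3-oxododecanoate
Product: 21 methyl (2Z,6R,7R,10S)-3-(tert-butyldimethylsilyloxy)-6,7:10,11-diepoxy-7,11-dimethyldodec-2-enoate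
Conditions: NaH, THF, 0 °C; t-BuMe2SiCl, 0 °C to rt
Reagents that add atoms: tert-butyldimethylsilyl chloride, CC(C)(C)[Si](C)(C)Cl
Why: O-silylation of the chelated sodium enolate gives the enol ether with the nucleophilic carbon fixed between the two carbonyl-derived carbons; basic, Lewis acid-free conditions leave the epoxides intact, and the alkene geometry has no stereochemical consequence.

Step 14
Reactants: 21 methyl (2Z,6R,7R,10S)-3-(tert-butyldimethylsilyloxy)-6,7:10,11-diepoxy-7,11-dimethyldodec-2-enoate
Product: 22 methyl (3S,5aR,6R,9aR)-3-(tert-butyldimethylsilyloxy)-2,2,5a-trimethyl-7-oxodecahydro-1-benzoxepine-6-carboxylate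
Conditions: t-BuMe2SiOTf (0.3 equiv), 2,6-di-tert-butyl-4-methylpyridine (0.5 equiv), CH2Cl2, −78 °C; aq. NaHCO3
Reagents that add atoms: none
Why: Tandem oxa- and carbacyclisation of a 1,5-diepoxide with an enol silane terminator. Silylation of the terminal epoxide lets the internal epoxide oxygen attack its tertiary carbon (C3 keeps its configuration and becomes the silyl ether), and the epoxonium ion is opened at its tertiary carbon with inversion by the enol ether, giving the trans ring fusion with C9a retained. The released silyl group carries the chain, and the ester at C6 settles equatorial.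

Step 15
Reactants: 22 methyl (3S,5aR,6R,9aR)-3-(tert-butyldimethylsilyloxy)-2,2,5a-trimethyl-7-oxodecahydro-1-benzoxepine-6-carboxylate
Product: 23 (3S,5aR,6S,9aR)-3-(tert-butyldimethylsilyloxy)-6-(hydroxymethyl)-2,2,5a-trimethyldecahydro-1-benzoxepin-7-ol (C7 epimers)
Conditions: LiAlH4, THF, 0 °C to rt
Reagents that add atoms: none
Why: Hydride reduction of ketone and ester to the 1,3-diol; the C7 configuration does not matter because it is oxidised again in step 18.

Step 16
Reactants: 23 (3S,5aR,6S,9aR)-3-(tert-butyldimethylsilyloxy)-6-(hydroxymethyl)-2,2,5a-trimethyldecahydro-1-benzoxepin-7-ol (C7 epimers)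
Product: 24 (3S,5aR,6R,9aR)-3-(tert-butyldimethylsilyloxy)-7-hydroxy-2,2,5a-trimethyldecahydro-1-benzoxepine-6-carbaldehyde (C7 epimers)
Conditions: TEMPO (10 mol %), PhI(OAc)2, CH2Cl2, rt
Reagents that add atoms: none
Why: Oxoammonium oxidation selects the primary over the secondary alcohol and stops at the aldehyde under near-neutral conditions, so the equatorial C6 centre is kept.

Step 17
Reactants: 24 (3S,5aR,6R,9aR)-3-(tert-butyldimethylsilyloxy)-7-hydroxy-2,2,5a-trimethyldecahydro-1-benzoxepine-6-carbaldehyde (C7 epimers)
Product: 25 (3S,5aR,6R,9aR)-3-(tert-butyldimethylsilyloxy)-6-ethenyl-2,2,5a-trimethyldecahydro-1-benzoxepin-7-ol (C7 epimers)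
Conditions: Ph3PCH3Br, KOtBu, THF, 0 °C (aldehyde added to excess ylide)
Reagents that add atoms: methyltriphenylphosphonium bromide, C[P+](c1ccccc1)(c1ccccc1)c1ccccc1.[Br-]
Why: Wittig methylenation supplies the second bridge carbon; addition to excess ylide at low temperature outruns retro-aldol of the β-hydroxy aldehyde, and the equatorial C6 substituent is also the thermodynamic one.

Step 18
Reactants: 25 (3S,5aR,6R,9aR)-3-(tert-butyldimethylsilyloxy)-6-ethenyl-2,2,5a-trimethyldecahydro-1-benzoxepin-7-ol (C7 epimers)
Product: 26 (3S,5aR,6R,9aR)-3-(tert-butyldimethylsilyloxy)-6-ethenyl-2,2,5a-trimethyloctahydro-1-benzoxepin-7(2H)-one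
Conditions: Dess–Martin periodinane, NaHCO3, CH2Cl2, 0 °C to rt
Reagents that add atoms: none
Why: Buffered Dess–Martin oxidation gives the α-vinyl ketone without moving the alkene into conjugation; both C7 epimers converge.

Step 19
Reactants: 26 (3S,5aR,6R,9aR)-3-(tert-butyldimethylsilyloxy)-6-ethenyl-2,2,5a-trimethyloctahydro-1-benzoxepin-7(2H)-one
Product: 27 (3S,5aR,6R,7S,9aR)-3-(tert-butyldimethylsilyloxy)-6-ethenyl-2,2,5a,7-tetramethyldecahydro-1-benzoxepin-7-ol
Conditions: MeLi, CeCl3, THF, −78 °C
Reagents that add atoms: methyllithium, [Li]C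
Why: Organocerium 1,2-addition avoids enolisation of the doubly activated C6 hydrogen; axial approach is blocked by the syn-axial C5a methyl, so methyl enters equatorially and the hydroxyl ends up axial, setting C7 as (S).

Step 20
Reactants: 27 (3S,5aR,6R,7S,9aR)-3-(tert-butyldimethylsilyloxy)-6-ethenyl-2,2,5a,7-tetramethyldecahydro-1-benzoxepin-7-ol; 13 (1R,3aR,7S,8aR)-7-(tert-butyldimethylsilyloxy)-4,4,6-trimethyl-3,3a,4,7,8,8a-hexahydro-2H-spiro[azulene-1,2'-oxiran]-5-yl trifluoromethanesulfonate
Product: 29 (3S,5aR,6R,7S,9aR)-3-(tert-butyldimethylsilyloxy)-6-{2-[(1R,3aR,7S,8aR)-7-(tert-butyldimethylsilyloxy)-4,4,6-trimethyl-3,3a,4,7,8,8a-hexahydro-2H-spiro[azulene-1,2'-oxiran]-5-yl]ethyl}-2,2,5a,7-tetramethyldecahydro-1-benzoxepin-7-ol, via alkylborane 28 (not isolated)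
Conditions: 27: 9-BBN (2.5 equiv), THF, 0 to 50 °C; then 3 M aq. Cs2CO3, 13, Pd(dppf)Cl2 (10 mol %), AsPh3, DMF, 50 °C
Reagents that add atoms: none
Why: B-alkyl Suzuki–Miyaura coupling: anti-Markovnikov hydroboration of the vinyl group, then oxidative addition of zerovalent palladium into the enol triflate and transfer of the primary alkyl group. No stereocentre is touched, and the epoxide, silyl ethers and tertiary alcohol tolerate the aqueous carbonate.

Step 21
Reactants: 29 (the coupled spiro-epoxide of step 20)
Product: 30 (3S,5aR,6R,7S,9aR)-3-(tert-butyldimethylsilyloxy)-6-{2-[(1R,3aR,7S,8aR)-7-(tert-butyldimethylsilyloxy)-1-hydroxy-1,4,4,6-tetramethyl-1,2,3,3a,4,7,8,8a-octahydroazulen-5-yl]ethyl}-2,2,5a,7-tetramethyldecahydro-1-benzoxepin-7-ol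
Conditions: LiBHEt3, THF, 0 °C to rt
Reagents that add atoms: none
Why: Triethylborohydride opens the 1,1-disubstituted epoxide by SN2 attack at its CH2 carbon, turning it into the C1 methyl and leaving the hydroxyl on the face fixed in step 7; nothing else in 29 is reducible.

Step 22
Reactants: 30 (the bis-silyl ether of step 21)
Product: 31 (3S,5aR,6R,7S,9aR)-6-{2-[(1R,3aR,7S,8aR)-1,7-dihydroxy-1,4,4,6-tetramethyl-1,2,3,3a,4,7,8,8a-octahydroazulen-5-yl]ethyl}-2,2,5a,7-tetramethyldecahydro-1-benzoxepine-3,7-diol
Conditions: Bu4NF, THF, 50 °C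
Reagents that add atoms: none
Why: Fluoride cleaves both silyl ethers without acid, so the tertiary alcohols and the allylic carbinol are not exposed to ionising conditions.

## Compound list

1 | (R)-4-(tert-butyldimethylsilyloxy)cyclopent-2-en-1-one | O=C1C=C[C@H](O[Si](C)(C)C(C)(C)C)C1 | starting material
2 | (S)-tert-butyl{[3-(dimethylphenylsilyloxy)cyclopent-3-en-1-yl]oxy}dimethylsilane | C[Si](C)(c1ccccc1)OC1=CC[C@H](O[Si](C)(C)C(C)(C)C)C1 | intermediate
3 | 5-methylhex-4-enoic acid | CC(C)=CCCC(=O)O | starting material
4 | 1-(5-methylhex-4-enoyl)imidazole | CC(C)=CCCC(=O)n1ccnc1 | intermediate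
5 | lithium (S)-4-(tert-butyldimethylsilyloxy)cyclopent-1-en-1-olate | [Li+].[O-]C1=CC[C@H](O[Si](C)(C)C(C)(C)C)C1 | intermediate
6 | (4S)-4-(tert-butyldimethylsilyloxy)-2-(5-methylhex-4-enoyl)cyclopentan-1-one (C2 undefined, enolised) | CC(C)=CCCC(=O)C1C[C@H](O[Si](C)(C)C(C)(C)C)CC1=O | intermediate
7 | (4S)-4-(tert-butyldimethylsilyloxy)-2-(5-methylhex-4-enoyl)cyclopent-1-en-1-yl acetate | CC(=O)OC1=C(C(=O)CCC=C(C)C)C[C@H](O[Si](C)(C)C(C)(C)C)C1 | intermediate
8 | 9-(tert-butyldimethylsilyloxy)-6,6-dimethyl-2-oxotricyclo[5.3.0.0(1,5)]dec-7-yl acetate; cyclobutane cis-fused to both five-membered rings, new bonds anti to the silyloxy group | CC(=O)O[C@@]12C[C@@H](O[Si](C)(C)C(C)(C)C)C[C@@]13C(=O)CC[C@H]3C2(C)C | intermediate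
9 | (3aR,7S,8aR)-7-(tert-butyldimethylsilyloxy)-4,4-dimethyloctahydroazulene-1,5-dione (cis-fused) | C1C(=O)C(C)(C)[C@@H]2CCC(=O)[C@@H]2C[C@@H]1O[Si](C)(C)C(C)(C)C | intermediate
10 | (3aR,7S,8aR)-7-(tert-butyldimethylsilyloxy)-4,4-dimethyl-1-methylideneoctahydroazulen-5-one | C1C(=O)C(C)(C)[C@@H]2CCC(=C)[C@@H]2C[C@@H]1O[Si](C)(C)C(C)(C)C | intermediate
11 | (1R,3aR,7S,8aR)-7-(tert-butyldimethylsilyloxy)-4,4-dimethyloctahydrospiro[azulene-1,2'-oxiran]-5-one (epoxide oxygen syn to the fusion hydrogens) | C1C(=O)C(C)(C)[C@@H]2CC[C@@]3(OC3)[C@@H]2C[C@@H]1O[Si](C)(C)C(C)(C)C | intermediate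
12 | (1R,3aR,7S,8aR)-7-(tert-butyldimethylsilyloxy)-4,4,6-trimethyloctahydrospiro[azulene-1,2'-oxiran]-5-one (C6 epimers) | CC1C(=O)C(C)(C)[C@@H]2CC[C@@]3(OC3)[C@@H]2C[C@@H]1O[Si](C)(C)C(C)(C)C | intermediate
13 | (1R,3aR,7S,8aR)-7-(tert-butyldimethylsilyloxy)-4,4,6-trimethyl-3,3a,4,7,8,8a-hexahydro-2H-spiro[azulene-1,2'-oxiran]-5-yl trifluoromethanesulfonate | CC1=C(OS(=O)(=O)C(F)(F)F)C(C)(C)[C@@H]2CC[C@@]3(OC3)[C@@H]2C[C@@H]1O[Si](C)(C)C(C)(C)C | intermediate
14 | geraniol | CC(C)=CCC/C(C)=C/CO | starting material
15 | (2R,3R)-2,3-epoxygeraniol | OC[C@H]1O[C@]1(C)CCC=C(C)C | intermediate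
16 | (2R,3R,6S)-2,3:6,7-diepoxygeraniol | OC[C@H]1O[C@]1(C)CC[C@@H]1OC1(C)C | intermediate
17 | methyl acetoacetate | COC(=O)CC(C)=O | starting material
18 | (2R,3R,6S)-2,3:6,7-diepoxygeranyl trifluoromethanesulfonate | FC(F)(F)S(=O)(=O)OC[C@H]1O[C@]1(C)CC[C@@H]1OC1(C)C | intermediate
19 | methyl acetoacetate dianion, sodium lithium salt | [Na+].[Li+].[CH2-]C(=O)[CH-]C(=O)OC | intermediate
20 | methyl (6R,7R,10S)-6,7:10,11-diepoxy-7,11-dimethyl-3-oxododecanoate | COC(=O)CC(=O)CC[C@H]1O[C@]1(C)CC[C@@H]1OC1(C)C | intermediate
21 | methyl (2Z,6R,7R,10S)-3-(tert-butyldimethylsilyloxy)-6,7:10,11-diepoxy-7,11-dimethyldodec-2-enoate | COC(=O)/C=C(\O[Si](C)(C)C(C)(C)C)CC[C@H]1O[C@]1(C)CC[C@@H]1OC1(C)C | intermediate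
22 | methyl (3S,5aR,6R,9aR)-3-(tert-butyldimethylsilyloxy)-2,2,5a-trimethyl-7-oxodecahydro-1-benzoxepine-6-carboxylate (trans-fused, ester equatorial) | COC(=O)[C@@H]1[C@@]2(C)CC[C@H](O[Si](C)(C)C(C)(C)C)C(C)(C)O[C@@H]2CCC1=O | intermediate
23 | (3S,5aR,6S,9aR)-3-(tert-butyldimethylsilyloxy)-6-(hydroxymethyl)-2,2,5a-trimethyldecahydro-1-benzoxepin-7-ol (C7 epimers) | OC[C@@H]1[C@@]2(C)CC[C@H](O[Si](C)(C)C(C)(C)C)C(C)(C)O[C@@H]2CCC1O | intermediate
24 | (3S,5aR,6R,9aR)-3-(tert-butyldimethylsilyloxy)-7-hydroxy-2,2,5a-trimethyldecahydro-1-benzoxepine-6-carbaldehyde (C7 epimers) | O=C[C@@H]1[C@@]2(C)CC[C@H](O[Si](C)(C)C(C)(C)C)C(C)(C)O[C@@H]2CCC1O | intermediate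
25 | (3S,5aR,6R,9aR)-3-(tert-butyldimethylsilyloxy)-6-ethenyl-2,2,5a-trimethyldecahydro-1-benzoxepin-7-ol (C7 epimers) | C=C[C@@H]1[C@@]2(C)CC[C@H](O[Si](C)(C)C(C)(C)C)C(C)(C)O[C@@H]2CCC1O | intermediate
26 | (3S,5aR,6R,9aR)-3-(tert-butyldimethylsilyloxy)-6-ethenyl-2,2,5a-trimethyloctahydro-1-benzoxepin-7(2H)-one | C=C[C@@H]1[C@@]2(C)CC[C@H](O[Si](C)(C)C(C)(C)C)C(C)(C)O[C@@H]2CCC1=O | intermediate
27 | (3S,5aR,6R,7S,9aR)-3-(tert-butyldimethylsilyloxy)-6-ethenyl-2,2,5a,7-tetramethyldecahydro-1-benzoxepin-7-ol (7-OH axial) | C=C[C@@H]1[C@@]2(C)CC[C@H](O[Si](C)(C)C(C)(C)C)C(C)(C)O[C@@H]2CC[C@]1(C)O | intermediate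
28 | 9-{2-[(3S,5aR,6R,7S,9aR)-3-(tert-butyldimethylsilyloxy)-7-hydroxy-2,2,5a,7-tetramethyldecahydro-1-benzoxepin-6-yl]ethyl}-9-borabicyclo[3.3.1]nonane | B1(CC[C@@H]2[C@@]3(C)CC[C@H](O[Si](C)(C)C(C)(C)C)C(C)(C)O[C@@H]3CC[C@]2(C)O)C2CCCC1CCC2 | intermediate
29 | coupled spiro-epoxide: 27 (as its ethyl chain) joined at C5 of the ring system of 13, name as in step 20 | CC1=C(CC[C@@H]2[C@@]3(C)CC[C@H](O[Si](C)(C)C(C)(C)C)C(C)(C)O[C@@H]3CC[C@]2(C)O)C(C)(C)[C@@H]2CC[C@@]3(OC3)[C@@H]2C[C@@H]1O[Si](C)(C)C(C)(C)C | intermediate
30 | 3,7'-bis(tert-butyldimethylsilyl) ether of the target, name as in step 21 | CC1=C(CC[C@@H]2[C@@]3(C)CC[C@H](O[Si](C)(C)C(C)(C)C)C(C)(C)O[C@@H]3CC[C@]2(C)O)C(C)(C)[C@@H]2CC[C@@](C)(O)[C@@H]2C[C@@H]1O[Si](C)(C)C(C)(C)C | intermediate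
31 | (3S,5aR,6R,7S,9aR)-6-{2-[(1R,3aR,7S,8aR)-1,7-dihydroxy-1,4,4,6-tetramethyl-1,2,3,3a,4,7,8,8a-octahydroazulen-5-yl]ethyl}-2,2,5a,7-tetramethyldecahydro-1-benzoxepine-3,7-diol | CC1=C(CC[C@@H]2[C@@]3(C)CC[C@H](O)C(C)(C)O[C@@H]3CC[C@]2(C)O)C(C)(C)[C@@H]2CC[C@@](C)(O)[C@@H]2C[C@@H]1O | target

## Step count and risks

Total: 22 steps. Longest linear sequence: 13 steps (14 to 31 through steps 10–22). The ring C/D arm from 1 is 11 steps to 31, and step 2 is a one-step side branch.

**Step 5 (key step).** The carbonate treatment is the most likely point of failure. The β-silyloxy group of the new ring C ketone can be lost by elimination, and the C8a centre can equilibrate towards a trans ring fusion. On the photochemical side, the second bond joins two fully substituted carbons, so disproportionation of the 1,4-biradical may compete. Facial discrimination may also be only moderate, because the silyloxy carbon is 1,3 to both reacting carbons. Fallback: from 6, acylate with benzyl chloroformate and pyridine to the enol benzyl carbonate F1, irradiate as before to the cyclobutyl benzyl carbonate F2, and unmask by hydrogenolysis (H2, Pd/C, EtOAc). Loss of toluene and CO2 gives the cyclobutanol, which fragments under neutral conditions with kinetic protonation at C8a on the face away from CMe2. This returns to the route at 9.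

**Step 14.** Activation of the internal epoxide may compete with that of the terminal one. The epoxonium ion may also be intercepted by triflate or lost by elimination before the weakly nucleophilic β-silyloxy enoate attacks, giving tetrahydrofuran-type or monocyclic products. Fallback by stepwise ring formation from 15:
- Alkylate the acetoacetate dianion with the triflate of 15 to give the mono-epoxy β-keto ester F3.
- Close ring B by the classical epoxide-initiated, β-keto ester-terminated cyclisation (SnCl4, CH2Cl2, −78 °C) to the hydroxy keto ester F4.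
- Epoxidise the prenyl alkene with the same L-fructose-derived ketone and KHSO5 to the hydroxy epoxide F5.
- Close the oxepane by acid-promoted endo opening at the tertiary epoxide carbon (BF3·OEt2, CH2Cl2, −78 °C) to the oxepanol F6.
- Silylate with t-BuMe2SiOTf and 2,6-lutidine, returning at 22.

**Step 20.** Oxidative addition and transmetalation at a tetrasubstituted triflate flanked by a quaternary carbon may be slow. Protodeboronation or β-hydride elimination of the alkyl group and hydrolysis of the triflate could then take over. Fallback by an sp2–sp2 union from 27: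
- Ozonolysis (O3, CH2Cl2/MeOH, −78 °C; Me2S) to the hydroxy aldehyde F7.
- Chromium-mediated boron olefination (CrCl2, Cl2CHB(pin), LiI, THF; Takai–Utimoto type) to the (E)-alkenylboronate F8.
- Suzuki–Miyaura coupling with 13 (Pd(PPh3)4, aq. K3PO4, dioxane) to the diene F9.
- Diimide reduction (2-nitrobenzenesulfonyl hydrazide, Et3N) of the disubstituted alkene only, returning at 29.

**Step 4.** Acetylation may fall on the side-chain enol oxygen. That isomer would enter a crossed cycloaddition and, after fragmentation, give a non-fused diketone. Fallback: irradiate the hydrogen-bonded enol of 6 itself (the original de Mayo reaction of a free 1,3-diketone). The two enol tautomers interconvert, the ring-enol channel with its three-atom tether is drained, and the cyclobutanol fragments spontaneously. This goes from 6 straight to 9 and no new compound arises (F0).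

**Step 9.** The hindered α-methine may resist deprotonation, or the tetrasubstituted potassium enolate may expel the β-silyloxy group before it is trapped. Fallback from 11: α-methylenation (LiN(SiMe3)2, then dimethylmethyleneiminium iodide; MeI, NaHCO3) to the exo-methylene ketone F10. Conjugate reduction with LiBH(s-Bu)3 at −78 °C then generates the same tetrasubstituted enolate regiospecifically without a deprotonation, and it is trapped with PhNTf2. This bypasses 12 and returns at 13.

## Further compounds

F1 | step 5 | benzyl (4S)-4-(tert-butyldimethylsilyloxy)-2-(5-methylhex-4-enoyl)cyclopent-1-en-1-yl carbonate | O=C(OCc1ccccc1)OC1=C(C(=O)CCC=C(C)C)C[C@H](O[Si](C)(C)C(C)(C)C)C1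
F2 | step 5 | benzyl 9-(tert-butyldimethylsilyloxy)-6,6-dimethyl-2-oxotricyclo[5.3.0.0(1,5)]dec-7-yl carbonate (stereochemistry as 8) | O=C(OCc1ccccc1)O[C@@]12C[C@@H](O[Si](C)(C)C(C)(C)C)C[C@@]13C(=O)CC[C@H]3C2(C)C
F3 | step 14 | methyl (6R,7R)-6,7-epoxy-7,11-dimethyl-3-oxododec-10-enoate | COC(=O)CC(=O)CC[C@H]1O[C@]1(C)CCC=C(C)C
F4 | step 14 | methyl (1R,2R,3R)-3-hydroxy-2-methyl-2-(4-methylpent-3-en-1-yl)-6-oxocyclohexane-1-carboxylate | COC(=O)[C@@H]1[C@@](C)(CCC=C(C)C)[C@H](O)CCC1=O
F5 | step 14 | methyl (1R,2R,3R)-2-{2-[(2S)-3,3-dimethyloxiran-2-yl]ethyl}-3-hydroxy-2-methyl-6-oxocyclohexane-1-carboxylate | COC(=O)[C@@H]1[C@@](C)(CC[C@@H]2OC2(C)C)[C@H](O)CCC1=O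
F6 | step 14 | methyl (3S,5aR,6R,9aR)-3-hydroxy-2,2,5a-trimethyl-7-oxodecahydro-1-benzoxepine-6-carboxylate | COC(=O)[C@@H]1[C@@]2(C)CC[C@H](O)C(C)(C)O[C@@H]2CCC1=O
F7 | step 20 | (3S,5aR,6R,7S,9aR)-3-(tert-butyldimethylsilyloxy)-7-hydroxy-2,2,5a,7-tetramethyldecahydro-1-benzoxepine-6-carbaldehyde | O=C[C@@H]1[C@@]2(C)CC[C@H](O[Si](C)(C)C(C)(C)C)C(C)(C)O[C@@H]2CC[C@]1(C)O
F8 | step 20 | (3S,5aR,6R,7S,9aR)-3-(tert-butyldimethylsilyloxy)-2,2,5a,7-tetramethyl-6-[(E)-2-(4,4,5,5-tetramethyl-1,3,2-dioxaborolan-2-yl)ethenyl]decahydro-1-benzoxepin-7-ol | CC1(C)OB(/C=C/[C@@H]2[C@@]3(C)CC[C@H](O[Si](C)(C)C(C)(C)C)C(C)(C)O[C@@H]3CC[C@]2(C)O)OC1(C)C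
F9 | step 20 | (E)-ethenylene-bridged analogue of 29 (diene) | CC1=C(/C=C/[C@@H]2[C@@]3(C)CC[C@H](O[Si](C)(C)C(C)(C)C)C(C)(C)O[C@@H]3CC[C@]2(C)O)C(C)(C)[C@@H]2CC[C@@]3(OC3)[C@@H]2C[C@@H]1O[Si](C)(C)C(C)(C)C
F0 | step 4 | none | none
F10 | step 9 | (1R,3aR,7S,8aR)-7-(tert-butyldimethylsilyloxy)-4,4-dimethyl-6-methylideneoctahydrospiro[azulene-1,2'-oxiran]-5-one | C=C1C(=O)C(C)(C)[C@@H]2CC[C@@]3(OC3)[C@@H]2C[C@@H]1O[Si](C)(C)C(C)(C)C
A1 | alternative 1 | (1R,3aR,8aR)-1-hydroxy-1,4,4,5,6-pentamethyl-2,3,3a,4,8,8a-hexahydroazulen-7(1H)-one | CC1=C(C)C(C)(C)[C@@H]2CC[C@@](C)(O)[C@@H]2CC1=O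
A2 | alternative 1 | (5R)-2,3,4,4-tetramethyl-5-(3-oxobutyl)cyclohepta-2,6-dien-1-one | CC(=O)CC[C@@H]1C=CC(=O)C(C)=C(C)C1(C)C
A3 | alternative 2 | 3-allyl-6-(tert-butyldimethylsilyloxy)-3,7,7-trimethyl-2,3,6,7-tetrahydrooxepine-2-carboxylic acid (stereochemistry as drawn) | C=CC[C@@]1(C)C=C[C@H](O[Si](C)(C)C(C)(C)C)C(C)(C)O[C@@H]1C(=O)O
A4 | alternative 2 | 6-(tert-butyldimethylsilyloxy)-5,5-dimethyl-7-[(1Z)-2-methylpenta-1,4-dien-1-yl]-1,4-dioxepan-2-one (configuration matched to a boat transition state) | O=C1COC(C)(C)[C@@H](O[Si](C)(C)C(C)(C)C)[C@H](/C=C(\CC=C)C)O1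
A5 | alternative 3 | 1-(triethylsilyloxy)-7-(triisopropylsilyloxy)-1,4,4,6-tetramethyl-1,2,3,3a,4,6-hexahydroazulen-5(7H)-one (C6 epimers, other centres as drawn) | CC1C(=O)C(C)(C)[C@@H]2CC[C@@](C)(O[Si](CC)(CC)CC)C2=C[C@@H]1O[Si](C(C)C)(C(C)C)C(C)C
A6 | alternative 3 | 2,4-dibromo-2-methylpentan-3-one | CC(Br)C(=O)C(C)(C)Br
A7 | alternative 3 | triethyl({1-methyl-2-[(E)-2-(triisopropylsilyloxy)ethenyl]cyclopent-2-en-1-yl}oxy)silane (carbinol centre as drawn) | C[C@@]1(O[Si](CC)(CC)CC)CCC=C1/C=C/O[Si](C(C)C)(C(C)C)C(C)C
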